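The runs stem from a simulated flask with made-up constants; scatter was added.

The intermediate cannot be weighed: the earlier runs report solvolysis product and target, not it. Its split has to be read from what it leaves behind.

| flask | substrate | first nucleophile | second nucleophile | protic impurity | remark | time |
|---|---|---|---|---|---|---|
| west | 0.50 mM | 0.60 mM | 0.475 mM | 0.50 mM | run made earlier |  |
| north-east | 0.25 mM | 0.60 mM | 0.475 mM | 0.50 mM | run made earlier |  |
| north-west | 1 mM | 0.60 mM | 0.475 mM | 0.50 mM | run made earlier |  |
| north | 0.50 mM | 0.60 mM | 0.71 mM | 0.50 mM | run made earlier |  |
| Sunday's | 0.50 mM | 0.600 mM | 0.475 mM (in portions, 4, over 2.0 min) | 0.500 mM | first portion at the start, last at 2.0 min | 2.5 min |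
| Wednesday's | 0.50 mM | 0.600 mM | 0.475 mM (fed, over 2.0 min) | 0.500 mM | all else is in the flask from the start; the feed brings no volume worth counting | 2.5 min |
| Thursday's | 0.50 mM (fed, over 2.0 min) | 0.600 mM | 0.475 mM | 0.500 mM | all else is in the flask from the start; the feed brings no volume worth counting | 2.5 min |
| Saturday's | 0.50 mM | 0.600 mM | 0.475 mM | 0.500 mM | everything together at the start | 2.5 min |

west run (percent of the substrate charged)

| time / s | solvolysis product / % | target / % |
|---|---|---|
| 20.0 | 26.3 | 0.9 |
| 40.0 | 42.1 | 0 |
| 50.0 | 47.9 | 1.0 |
| 80.0 | 59.7 | 0 |
| 90.0 | 61.3 | 0 |

north-east run (percent of the substrate charged)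

| time / min | solvolysis product / % | target / % |
|---|---|---|
| 0.200 | 17.6 | 1.2 |
| 0.417 | 31.3 | 1.7 |
| 0.667 | 40.7 | 0 |
| 1.33 | 59.2 | 0 |
| 2.50 | 66.8 | 1.7 |

north-west run (percent of the substrate charged)

| time / min | solvolysis product / % | target / % |
|---|---|---|
| 0.500 | 36.4 | 0 |
| 1.00 | 53.5 | 0 |
| 1.50 | 65.5 | 0 |
| 2.00 | 69.3 | 0 |
| 2.50 | 72.8 | 0 |

north run (percent of the substrate charged)

| time / min | solvolysis product / % | target / % |
|---|---|---|
| 0.200 | 13.1 | 0 |
| 0.417 | 28.3 | 0 |
| 0.667 | 37.2 | 0 |
| 1.33 | 53.0 | 2.5 |
| 2.50 | 59.4 | 0 |

(standard deviation of a reading: 1 percentage point)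

- a species is counted by the substrate in it: one side product counts as two
- on the list of suspects stand: substrate -> intermediate; first nucleophile + intermediate <-> target; second nucleophile + intermediate -> other capture product; intermediate -> solvolysis product; first nucleophile + protic impurity -> quenched reagent; substrate + target -> side product

- the flask that comes out highest in amount of solvolysis product, in percent of the substrate charged; "all alike" if 1.5 percentage points covers them all (Sunday's / Wednesday's / Thursday's / Saturday's / all alike)
- amount of solvolysis product at the end, in percent of the substrate charged, Sunday's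
- amount of solvolysis product at the end, in percent of the substrate charged, Wednesday's
- amount of solvolysis product at the end, in percent of the substrate charged, Thursday's
- amount of solvolysis product at the end, in percent of the substrate charged, Saturday's

Let D be the concentration of second nucleophile. On the list of suspects, the intermediate, formed from substrate, goes to other capture product (capture) at a rate first order in D and to solvolysis product with no D in its rate, so D orders the split. Target stays at 1.0% or below in the west run, with a scatter of 1 percentage point, so it is reckoned as no sink.

The north-east readings give a first-order substrate constant k of 1.41 min⁻¹, so 97.0% is reckoned to have reacted by 2.5 min. In the north-west run, that conversion minus the solvolysis reading is capture. This reads 0.981 mM⁻¹ for s, the trap coefficient or selectivity factor: capture over solvolysis per mM of D. The solvolysis share is the reciprocal of one plus sD, with D taken as the average met by the intermediate as it forms.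

Turned round: for Wednesday's to tie with Saturday's within 1.5 points, feeding would have to leave that met D nearly unchanged, so the substrate would have to outlast the feed. Here k times the feed time tf of 2.0 min is 2.82, and a steady feed shows the intermediate a fraction 0.334 of the charge. Wednesday's is therefore reckoned to meet 0.158 mM, capture's draw uncounted, and Sunday's, with evenly spaced portions, 0.190 mM.

Saturday's repeats the west recipe, so scaling the last west reading by conversion gives 67.7%, which corresponds to a met D of 0.443 mM. Wednesday's meets the least, and reckons to 84.0%, Sunday's to 81.8%. The reckoned gap of 16 points from Wednesday's to Saturday's stands against a margin of 1.5 points. Thursday's is reckoned with Saturday's split and with 16.5% of its substrate unreacted at the end, giving 58.2%.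

The forecast names Wednesday's as highest, on “little trap present early”, with 84%, 86%, 59% and 69% for Sunday's, Wednesday's, Thursday's and Saturday's, its values for Sunday's and Wednesday's standing above this reckoning.

The flasks give 84.3%, 86.5%, 59.3% and 68.3% in that order, so Wednesday's is highest.

    substrate → intermediate (k = 0.0254 s⁻¹)
    first nucleophile + intermediate ⇌ target (K = 1100 L mol⁻¹, k = 4490 L mol⁻¹ s⁻¹)
    second nucleophile + intermediate → other capture product (k = 2190 L mol⁻¹ s⁻¹)
    intermediate → solvolysis product (k = 2.04 s⁻¹)
    first nucleophile + protic impurity → quenched reagent (k = 12.9 L mol⁻¹ s⁻¹)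
    substrate + target → side product (k = 25.2 L mol⁻¹ s⁻¹)

Dividing the simulated capture-to-solvolysis ratio of Wednesday's at 2.50 min by s gives a met D of 0.129 mM, against the 0.158 mM reckoned. The neighbour is Wednesday's with 1.2 mM of second nucleophile. The same fraction gives it a met D of 0.400 mM, and the same conversion gives 69.7% of solvolysis product. The neighbour itself ends at 75.2%, with 22.2% of other capture product and 2.21% of substrate.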